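**Retrosynthetic overview**

1. Target ⇐ its bis-silyl ether ⇐ 3-oxo-4-aryloxy cis-decalin: fluoride desilylation at the end; the C3 carbonyl is a temporary activating group and is removed by reduction and Barton–McCombie deoxygenation.
2. 3-Oxo-4-aryloxy cis-decalin ⇐ 3-hydroxy-3-(1-aryloxyvinyl) cis-hydrindane by acid-triggered semipinacol ring expansion: ring A (C4–C3–C2–C1–C10–C5) grows from the cyclopentane C3–C2–C1–C10–C5. Enabling feature: C4 carries CH3 and the aryl ether oxygen and is bonded to the ring-fusion methine C5 and to C3, so with an extra OH on C3 it can start as an exocyclic aryloxocarbenium carbon that accepts the C3–C5 bond.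
3. Aryl enol ether ⇐ aryl ester (Tebbe methylenation) ⇐ α-hydroxy acid + mono-silylated magnolol: the ester C–O bond becomes the tertiary ether C–O bond and the ester carbonyl carbon becomes C4.
4. α-Hydroxy acid ⇐ cis-hydrindane carboxylic acid (exo-face enediolate oxygenation) ⇐ keto ester (Mukaiyama hydration of the isopropenyl group, Wolff–Kishner removal of the C9 carbonyl).
5. cis-Hydrindane keto ester ⇐ (S)-carvone + methyl 4-chlorobutanoate (Mukaiyama–Michael addition anti to isopropenyl, then intramolecular enolate alkylation). Ring order: ring B (from carvone), then the cyclopentane, then ring A by expansion.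

Key step: step 11

Remark: the target SMILES is read as the cis-fused decalin (4R,5S,7R,10R) in terpenoid numbering (C4 carries CH3 and OAr, C5–H and C10–CH3 are at the ring fusion, C7 carries C11(CH3)2OH); this numbering is kept for all intermediates, and β denotes the face of the C10 methyl group.

**Route**

Step 1
Reactants: 1 methyl 4-chlorobutanoate
Product: 2 (4-chloro-1-methoxybut-1-enyloxy)trimethylsilane (E/Z mixture)
Conditions: LiN(iPr)2 (LDA), THF, −78 °C; Me3SiCl, −78 °C → rt; distillation
Reagents that add atoms: chlorotrimethylsilane, C[Si](C)(C)Cl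
Why: Kinetic deprotonation of the ester at −78 °C and O-silylation of the enolate (silyl ketene acetal formation) should be faster than 3-exo-tet closure onto the primary chloride; no stereocentre is formed.

Step 2
Reactants: 3 (S)-(+)-carvone; 2 (4-chloro-1-methoxybut-1-enyloxy)trimethylsilane
Product: 5 methyl 4-chloro-2-[2-methyl-3-oxo-5-(prop-1-en-2-yl)cyclohexyl]butanoate (C5–C3 bond α and trans to the C7 isopropenyl group; epimers at C3 and C10), via silyl enol ether 4 (not isolated)
Conditions: Tf2NH (2 mol%), CH2Cl2, −78 °C; then 1 M HCl, THF, 0 °C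
Reagents that add atoms: none
Why: Mukaiyama–Michael addition catalysed by the silyl triflimide formed in situ: the ketene acetal should attack C5 of the enone axially and anti to the equatorial isopropenyl group, which sets the C5–C3 bond α, while the epimeric centres C3 and C10 are both re-formed later.

Step 3
Reactants: 5 methyl 4-chloro-2-[2-methyl-3-oxo-5-(prop-1-en-2-yl)cyclohexyl]butanoate
Product: 6 methyl (3aS,6S,7aR)-3a-methyl-4-oxo-6-(prop-1-en-2-yl)octahydro-1H-indene-1-carboxylate (cis-fused; 5β-H; 10β-CH3; 7β-isopropenyl; C3 epimers)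
Conditions: KOtBu, THF/t-BuOH, 0 °C → rt
Reagents that add atoms: none
Why: Intramolecular enolate alkylation (5-exo-tet) through the more substituted C10 enolate: the axial C5 side chain can reach only the α face of C10, so the cyclopentane should be cis-fused and the new quaternary centre should carry CH3 on the β face, cis to 5-H and to the C7 substituent.

Step 4
Reactants: 6 methyl (3aS,6S,7aR)-3a-methyl-4-oxo-6-(prop-1-en-2-yl)octahydro-1H-indene-1-carboxylate
Product: 7 methyl (3aS,6S,7aR)-6-(2-hydroxypropan-2-yl)-3a-methyl-4-oxooctahydro-1H-indene-1-carboxylate (C3 epimers)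
Conditions: Co(acac)2 (20 mol%), PhSiH3, O2 (1 atm), THF/i-PrOH, rt
Reagents that add atoms: dioxygen, O=O
Why: Mukaiyama hydration (hydrogen atom transfer to the 1,1-disubstituted alkene, trapping of the tertiary radical by O2 and reduction) should give the Markovnikov tertiary alcohol without touching ketone or ester; no stereocentre is created.

Step 5
Reactants: 7 methyl (3aS,6S,7aR)-6-(2-hydroxypropan-2-yl)-3a-methyl-4-oxooctahydro-1H-indene-1-carboxylate
Product: 10 (3aS,6R,7aR)-6-(2-hydroxypropan-2-yl)-3a-methyloctahydro-1H-indene-1-carboxylic acid (cis-fused; C3 epimers), via potassium keto carboxylate 8 (not isolated), via hydrazone 9 (not isolated)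
Conditions: KOH, diethylene glycol, 110 °C; then N2H4·H2O, 140 → 200 °C; aq. HCl work-up
Reagents that add atoms: potassium hydroxide, [K+].[OH-]
Why: Saponification followed by Wolff–Kishner reduction (Huang-Minlon variant) should remove the C9 carbonyl; its neighbours C10 (quaternary) and C8 carry no stereochemical information, so only the irrelevant C3 centre can epimerise.

Step 6
Reactants: 10 (3aS,6R,7aR)-6-(2-hydroxypropan-2-yl)-3a-methyloctahydro-1H-indene-1-carboxylic acid
Product: 12 3a-methyl-6-[2-(triethylsilyloxy)propan-2-yl]octahydro-1H-indene-1-carboxylic acid (ring stereochemistry as in 10), via bis-silyl compound 11 (not isolated)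
Conditions: Et3SiOTf (2.5 equiv), 2,6-lutidine, CH2Cl2, 0 °C; then aq. NaHCO3/MeOH, rt; acidify to pH 4
Reagents that add atoms: triethylsilyl trifluoromethanesulfonate, CC[Si](CC)(CC)OS(=O)(=O)C(F)(F)F
Why: Silyl triflate silylation of the hindered tertiary alcohol; the silyl ester formed alongside should be solvolysed selectively by mild base, leaving the tertiary silyl ether as protection for the acid-triggered step and the xanthate step.

Step 7
Reactants: 12 3a-methyl-6-[2-(triethylsilyloxy)propan-2-yl]octahydro-1H-indene-1-carboxylic acid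
Product: 14 (1S,3aS,6R,7aS)-1-hydroxy-3a-methyl-6-[2-(triethylsilyloxy)propan-2-yl]octahydro-1H-indene-1-carboxylic acid (3β-OH; 3α-CO2H; 5β-H; 10β-CH3), via α-hydroperoxy acid 13 (not isolated)
Conditions: LiN(iPr)2 (2.3 equiv), THF, −78 → 40 °C; O2, −78 °C; P(OEt)3; aq. HCl to pH 3
Reagents that add atoms: dioxygen, O=O
Why: α-Hydroxylation of a carboxylic acid dianion (enediolate autoxidation, then reduction of the hydroperoxide): O2 should attack C3 from the open exo (β) face of the cis-hydrindane, away from ring B, giving 3β-OH and 3α-carboxyl.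

Step 8
Reactants: 15 magnolol (5,5'-diallylbiphenyl-2,2'-diol)
Product: 16 5,5'-diallyl-2'-(triisopropylsilyloxy)biphenyl-2-ol
Conditions: iPr3SiCl (1.0 equiv), imidazole, DMF, 0 °C → rt
Reagents that add atoms: chlorotri(propan-2-yl)silane, CC(C)[Si](Cl)(C(C)C)C(C)C
Why: Statistical monosilylation of the C2-symmetric biphenol with one equivalent of the bulky silyl chloride; unreacted 15 and the bis-silyl ether can be recycled.

Step 9
Reactants: 14 (1S,3aS,6R,7aS)-1-hydroxy-3a-methyl-6-[2-(triethylsilyloxy)propan-2-yl]octahydro-1H-indene-1-carboxylic acid; 16 5,5'-diallyl-2'-(triisopropylsilyloxy)biphenyl-2-ol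
Product: 17 5,5'-diallyl-2'-(triisopropylsilyloxy)biphenyl-2-yl ester of acid 14 (3β-OH; 5β-H; 10β-CH3; 11-O-SiEt3)
Conditions: EDC·HCl, DMAP (0.3 equiv), CH2Cl2, 0 °C → rt
Reagents that add atoms: none
Why: Steglich-type carbodiimide/DMAP esterification through the acylpyridinium ion; the tertiary 3-OH is too hindered to compete with the phenol and no stereocentre is touched.

Step 10
Reactants: 17 5,5'-diallyl-2'-(triisopropylsilyloxy)biphenyl-2-yl ester of acid 14
Product: 18 3β-hydroxy-3α-[1-(aryloxy)ethenyl] cis-hydrindane (aryl = 5,5'-diallyl-2'-(triisopropylsilyloxy)biphenyl-2-yl; 5β-H; 10β-CH3; 11-O-SiEt3)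
Conditions: Tebbe reagent Cp2Ti(μ-Cl)(μ-CH2)AlMe2 (3 equiv), pyridine, THF/toluene, −40 °C → rt; aq. NaOH work-up
Reagents that add atoms: Tebbe reagent Cp2Ti(μ-Cl)(μ-CH2)AlMe2 (SMILES of the open form Cp2Ti(Cl)CH2AlMe2), C[Al](C)C[Ti](Cl)(C1C=CC=C1)C1C=CC=C1
Why: Tebbe methylenation (cycloaddition of Cp2Ti=CH2 to the ester carbonyl and cycloreversion) should turn the aryl ester into the aryl enol ether, a transformation established for phenyl esters; the excess reagent covers the free hydroxyl, which is released again on work-up.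

Step 11
Reactants: 18 3β-hydroxy-3α-[1-(aryloxy)ethenyl] cis-hydrindane
Product: 20 4α-aryloxy-4β-methyl-3-oxo cis-decalin (5β-H; 10β-CH3; 7β-C(CH3)2OSiEt3; aryl = 5,5'-diallyl-2'-(triisopropylsilyloxy)biphenyl-2-yl), via aryloxocarbenium ion 19 (not isolated)
Conditions: Tf2NH (5 mol%), CH2Cl2, 4 Å molecular sieves, −60 → −20 °C; Et3N quench
Reagents that add atoms: none
Why: Markovnikov C-protonation of the aryl enol ether gives the tertiary aryloxocarbenium ion 19 at C4, and the C3–C5 ring bond, lying parallel to the empty p orbital, shifts from C3 to C4 while the C3 hydroxyl becomes the C3 ketone and returns the proton (protio-semipinacol rearrangement). The closest known reaction types are the oxocarbenium-initiated pinacol-type ring expansions of 1-(1-alkoxyvinyl)cycloalkanols and the acyloin (α-ketol) D-homoannulation, of which this is the O-aryl counterpart. Ring A is closed by a 1,2-shift of a ring bond, so that the cis-fused cyclopentane C3–C2–C1–C10–C5 takes up the exocyclic carbon C4 and becomes the six-membered ring C4–C3–C2–C1–C10–C5, ring B staying as it is. C5 migrates with retention, so the cis ring fusion (5β-H, 10β-CH3) passes unchanged into the decalin, and the new quaternary centre C4 is controlled by the C3 carbinol configuration (3β-OH, enol ether on the α face) together with the rotamer in which the oxocarbenium oxygen is anti to the C3–O bond and the small oxygen, not the methyl group, takes the inside (concave) position, which places OAr α and CH3 β. Two selectivities are needed: migration of C5 and not of C2, which the higher migratory aptitude of the more substituted methine carbon should secure, and C–C shift and not capture of the cation, which the anhydrous non-nucleophilic medium, the silyl caps on the second phenol and on the C11 hydroxyl, and the fact that the only arene carbon within reach of C4 lies meta to its silyloxy group should secure. The carbonyl carbon of ester 17 thus ends as the hindered tertiary alkyl aryl ether carbon, a bond that etherification or O-arylation of the tertiary alcohol is unlikely to give.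

Step 12
Reactants: 20 4α-aryloxy-4β-methyl-3-oxo cis-decalin
Product: 21 4α-aryloxy-4β-methyl cis-decalin-3-ol (C3 epimers; silyl ethers as in 20)
Conditions: NaBH4, THF/MeOH, 0 °C
Reagents that add atoms: none
Why: Borohydride reduction of the hindered α-aryloxy ketone; the configuration of the new C3 carbinol is irrelevant because C3 becomes CH2 in step 14.

Step 13
Reactants: 21 4α-aryloxy-4β-methyl cis-decalin-3-ol
Product: 22 O-(4α-aryloxy-4β-methyl cis-decalin-3-yl) S-methyl dithiocarbonate (C3 epimers)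
Conditions: NaH, imidazole (cat.), THF, 0 °C; CS2; then MeI, rt
Reagents that add atoms: carbon disulfide, S=C=S; iodomethane, CI
Why: Xanthate formation from the secondary alkoxide (addition to CS2, S-methylation); silyl ethers, allyl groups and the tertiary ether are inert.

Step 14
Reactants: 22 O-(4α-aryloxy-4β-methyl cis-decalin-3-yl) S-methyl dithiocarbonate
Product: 23 bis-silyl ether of the target (11-O-SiEt3; 2'-O-Si(iPr)3)
Conditions: Bu3SnH (3 equiv, 0.5 M), AIBN (cat.), toluene, 90 °C
Reagents that add atoms: none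
Why: Barton–McCombie radical deoxygenation; the high stannane concentration should make hydrogen transfer to the C3 radical faster than β-scission of the C4–O bond, and the C4, C5 and C10 centres are not involved.

Step 15
Reactants: 23 bis-silyl ether of the target
Product: 24 target, (4R,5S,7R,10R)-4-[(5,5'-diallyl-2'-hydroxybiphenyl-2-yl)oxy] cis-eudesman-11-ol
Conditions: Bu4NF (3 equiv), THF, 0 → 45 °C; aq. NH4Cl
Reagents that add atoms: none
Why: Fluoride-induced cleavage of the aryl and the tertiary alkyl silyl ethers; the tertiary alkyl aryl ether, the allyl groups and all stereocentres are unaffected.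

**Compound list**

1 | methyl 4-chlorobutanoate | COC(=O)CCCCl | starting material
2 | (4-chloro-1-methoxybut-1-enyloxy)trimethylsilane (E/Z mixture) | COC(=CCCCl)O[Si](C)(C)C | intermediate
3 | (S)-(+)-carvone | CC1=CC[C@@H](CC1=O)C(C)=C | starting material
4 | trimethylsilyl enol ether of 5 (Michael adduct before hydrolysis) | COC(=O)C(CCCl)[C@H]1C[C@H](C(C)=C)CC(O[Si](C)(C)C)=C1C | intermediate
5 | methyl 4-chloro-2-[2-methyl-3-oxo-5-(prop-1-en-2-yl)cyclohexyl]butanoate (C5–C3 bond trans to isopropenyl; epimers at C3 and C10) | COC(=O)C(CCCl)[C@H]1C[C@H](C(C)=C)CC(=O)C1C | intermediate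
6 | methyl (3aS,6S,7aR)-3a-methyl-4-oxo-6-(prop-1-en-2-yl)octahydro-1H-indene-1-carboxylate (cis-fused; C3 epimers) | COC(=O)C1CC[C@]2(C)C(=O)C[C@@H](C(C)=C)C[C@@H]21 | intermediate
7 | methyl (3aS,6S,7aR)-6-(2-hydroxypropan-2-yl)-3a-methyl-4-oxooctahydro-1H-indene-1-carboxylate | COC(=O)C1CC[C@]2(C)C(=O)C[C@@H](C(C)(C)O)C[C@@H]21 | intermediate
8 | potassium salt of the keto acid from 7 | [K+].[O-]C(=O)C1CC[C@]2(C)C(=O)C[C@@H](C(C)(C)O)C[C@@H]21 | intermediate
9 | C9 hydrazone of 8 | [K+].[O-]C(=O)C1CC[C@]2(C)C(=NN)C[C@@H](C(C)(C)O)C[C@@H]21 | intermediate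
10 | (3aS,6R,7aR)-6-(2-hydroxypropan-2-yl)-3a-methyloctahydro-1H-indene-1-carboxylic acid (C3 epimers) | OC(=O)C1CC[C@]2(C)CC[C@@H](C(C)(C)O)C[C@@H]21 | intermediate
11 | triethylsilyl ester and triethylsilyl ether of 10 | CC[Si](CC)(CC)OC(=O)C1CC[C@]2(C)CC[C@@H](C(C)(C)O[Si](CC)(CC)CC)C[C@@H]21 | intermediate
12 | 3a-methyl-6-[2-(triethylsilyloxy)propan-2-yl]octahydro-1H-indene-1-carboxylic acid (ring stereochemistry as in 10) | OC(=O)C1CC[C@]2(C)CC[C@@H](C(C)(C)O[Si](CC)(CC)CC)C[C@@H]21 | intermediate
13 | 3β-hydroperoxy acid from 12 | OC(=O)[C@]1(OO)CC[C@]2(C)CC[C@@H](C(C)(C)O[Si](CC)(CC)CC)C[C@@H]21 | intermediate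
14 | (1S,3aS,6R,7aS)-1-hydroxy-3a-methyl-6-[2-(triethylsilyloxy)propan-2-yl]octahydro-1H-indene-1-carboxylic acid (3β-OH; 3α-CO2H) | OC(=O)[C@]1(O)CC[C@]2(C)CC[C@@H](C(C)(C)O[Si](CC)(CC)CC)C[C@@H]21 | intermediate
15 | magnolol | C=CCc1ccc(O)c(-c2cc(CC=C)ccc2O)c1 | starting material
16 | 5,5'-diallyl-2'-(triisopropylsilyloxy)biphenyl-2-ol | C=CCc1ccc(O)c(-c2cc(CC=C)ccc2O[Si](C(C)C)(C(C)C)C(C)C)c1 | intermediate
17 | 5,5'-diallyl-2'-(triisopropylsilyloxy)biphenyl-2-yl ester of 14 | C=CCc1ccc(O[Si](C(C)C)(C(C)C)C(C)C)c(-c2cc(CC=C)ccc2OC(=O)[C@]2(O)CC[C@]3(C)CC[C@@H](C(C)(C)O[Si](CC)(CC)CC)C[C@@H]32)c1 | intermediate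
18 | 3β-hydroxy-3α-[1-(aryloxy)ethenyl] cis-hydrindane (aryl enol ether) | C=CCc1ccc(O[Si](C(C)C)(C(C)C)C(C)C)c(-c2cc(CC=C)ccc2OC(=C)[C@]2(O)CC[C@]3(C)CC[C@@H](C(C)(C)O[Si](CC)(CC)CC)C[C@@H]32)c1 | intermediate
19 | aryloxocarbenium ion at C4 from 18 (triflimide counter-ion) | C=CCc1ccc(O[Si](C(C)C)(C(C)C)C(C)C)c(-c2cc(CC=C)ccc2[O+]=C(C)[C@]2(O)CC[C@]3(C)CC[C@@H](C(C)(C)O[Si](CC)(CC)CC)C[C@@H]32)c1 | intermediate
20 | 4α-aryloxy-4β-methyl-3-oxo cis-decalin (5β-H; 10β-CH3; 11-O-SiEt3; 2'-O-Si(iPr)3) | C=CCc1ccc(O[Si](C(C)C)(C(C)C)C(C)C)c(-c2cc(CC=C)ccc2O[C@]2(C)C(=O)CC[C@]3(C)CC[C@@H](C(C)(C)O[Si](CC)(CC)CC)C[C@@H]32)c1 | intermediate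
21 | C3 alcohol from 20 (C3 epimers) | C=CCc1ccc(O[Si](C(C)C)(C(C)C)C(C)C)c(-c2cc(CC=C)ccc2O[C@]2(C)C(O)CC[C@]3(C)CC[C@@H](C(C)(C)O[Si](CC)(CC)CC)C[C@@H]32)c1 | intermediate
22 | C3 S-methyl xanthate of 21 | C=CCc1ccc(O[Si](C(C)C)(C(C)C)C(C)C)c(-c2cc(CC=C)ccc2O[C@]2(C)C(OC(=S)SC)CC[C@]3(C)CC[C@@H](C(C)(C)O[Si](CC)(CC)CC)C[C@@H]32)c1 | intermediate
23 | bis-silyl ether of the target | C=CCc1ccc(O[Si](C(C)C)(C(C)C)C(C)C)c(-c2cc(CC=C)ccc2O[C@]2(C)CCC[C@]3(C)CC[C@@H](C(C)(C)O[Si](CC)(CC)CC)C[C@@H]32)c1 | intermediate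
24 | (4R,5S,7R,10R)-4-[(5,5'-diallyl-2'-hydroxybiphenyl-2-yl)oxy] cis-eudesman-11-ol | C=CCc1ccc(O)c(-c2cc(CC=C)ccc2O[C@]2(C)CCC[C@]3(C)CC[C@@H](C(C)(C)O)C[C@@H]32)c1 | target

**Step count and risks**

Total step count: 15. Longest linear sequence: 14 steps (steps 1–7 and 9–15, from 1; step 8 is a one-step side branch).

Steps most likely to fail:

1. Step 11. What may go wrong: erosion of facial selectivity at C4 when the oxocarbenium rotamer with syn-clinal oxygens competes, next to capture of the cation before the C–C shift. Fallback (sets out from 14, comes back at 20): the carbinol configuration is inverted so that the other rotamer leads to the same C4 centre. Oxidative decarboxylation of 14 with Pb(OAc)4 should give the cis-hydrindan-3-one F1. Vinylmagnesium bromide with CeCl3 should add to its open β face to give the vinyl carbinol F2 (3α-OH). Ozonolysis (O3, then Me2S) should give the hydroxy aldehyde F3, and NaClO2 oxidation the hydroxy acid F4, the C3 epimer of 14. Esterification with 16 as in step 9 should give the aryl ester F5, and methylenation as in step 10 the aryl enol ether F6, which carries the enol ether on the open β face. Its acid-triggered ring expansion through the syn-clinal rotamer should give 20.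

2. Step 10. What may go wrong: incomplete methylenation because ring B shields the α-face ester carbonyl, and collapse of the oxatitanacyclobutane with loss of aryloxide. Fallback (sets out from 14, comes back at 18): C–O cross-coupling in place of carbonyl methylenation. MeLi in excess should turn the acid 14 into the methyl ketone F7. KN(SiMe3)2 (2.2 equiv) and PhNTf2 should give the hydroxy enol triflate F8 through the kinetic methyl enolate. Pd-catalysed coupling of F8 with phenol 16 (Pd2(dba)3, 2-(di-tert-butylphosphino)biphenyl, K3PO4, toluene) should give 18.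

3. Step 3. What may go wrong: 3-exo-tet closure of the ester enolate onto the chloride (cyclopropane formation) or retro-Michael cleavage competing with the 5-exo alkylation. Fallback (sets out from 3, comes back at 6): the acidic C3–H is blocked as a malonate. Michael addition of dimethyl malonate to 3 (NaOMe, MeOH) should give the malonate adduct F9. Alkylation of its malonate carbon with 1-bromo-2-chloroethane (NaH, DMF) should give the chloroethyl malonate F10, in which only the ketone can be enolised. KOtBu should then close the cyclopentane to the bicyclic diester F11, and Krapcho demethoxycarbonylation (LiCl, wet DMSO, 150 °C) should give 6.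

Further compounds
F1 | step 11 | cis-hydrindan-3-one (5β-H; 10β-CH3; 11-O-SiEt3) | O=C1CC[C@]2(C)CC[C@@H](C(C)(C)O[Si](CC)(CC)CC)C[C@@H]21
F2 | step 11 | 3β-vinyl-3α-hydroxy cis-hydrindane | C=C[C@@]1(O)CC[C@]2(C)CC[C@@H](C(C)(C)O[Si](CC)(CC)CC)C[C@@H]21
F3 | step 11 | 3α-hydroxy cis-hydrindane-3β-carbaldehyde | O=C[C@@]1(O)CC[C@]2(C)CC[C@@H](C(C)(C)O[Si](CC)(CC)CC)C[C@@H]21
F4 | step 11 | 3α-hydroxy cis-hydrindane-3β-carboxylic acid (C3 epimer of 14) | OC(=O)[C@@]1(O)CC[C@]2(C)CC[C@@H](C(C)(C)O[Si](CC)(CC)CC)C[C@@H]21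
F5 | step 11 | 5,5'-diallyl-2'-(triisopropylsilyloxy)biphenyl-2-yl ester of F4 | C=CCc1ccc(O[Si](C(C)C)(C(C)C)C(C)C)c(-c2cc(CC=C)ccc2OC(=O)[C@@]2(O)CC[C@]3(C)CC[C@@H](C(C)(C)O[Si](CC)(CC)CC)C[C@@H]32)c1
F6 | step 11 | 3α-hydroxy-3β-[1-(aryloxy)ethenyl] cis-hydrindane (C3 epimer of 18) | C=CCc1ccc(O[Si](C(C)C)(C(C)C)C(C)C)c(-c2cc(CC=C)ccc2OC(=C)[C@@]2(O)CC[C@]3(C)CC[C@@H](C(C)(C)O[Si](CC)(CC)CC)C[C@@H]32)c1
F7 | step 10 | 3α-acetyl-3β-hydroxy cis-hydrindane (methyl ketone from 14) | CC(=O)[C@]1(O)CC[C@]2(C)CC[C@@H](C(C)(C)O[Si](CC)(CC)CC)C[C@@H]21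
F8 | step 10 | 3β-hydroxy-3α-[1-(trifluoromethylsulfonyloxy)ethenyl] cis-hydrindane | C=C(OS(=O)(=O)C(F)(F)F)[C@]1(O)CC[C@]2(C)CC[C@@H](C(C)(C)O[Si](CC)(CC)CC)C[C@@H]21
F9 | step 3 | dimethyl 2-[2-methyl-3-oxo-5-(prop-1-en-2-yl)cyclohexyl]malonate (C5–C3 bond trans to isopropenyl) | COC(=O)C(C(=O)OC)[C@H]1C[C@H](C(C)=C)CC(=O)C1C
F10 | step 3 | dimethyl 2-(2-chloroethyl)-2-[2-methyl-3-oxo-5-(prop-1-en-2-yl)cyclohexyl]malonate | COC(=O)C(CCCl)(C(=O)OC)[C@H]1C[C@H](C(C)=C)CC(=O)C1C
F11 | step 3 | dimethyl cis-3a-methyl-4-oxo-6-(prop-1-en-2-yl)octahydro-1H-indene-1,1-dicarboxylate | COC(=O)C1(C(=O)OC)CC[C@]2(C)C(=O)C[C@@H](C(C)=C)C[C@@H]21
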